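**Strategy.** The 3,7-dioxabicyclo[3.3.0]octane core (C1 carbinol bridgehead, C2 syringyl CH, O3, C4, C5 CH bridgehead, C6 guaiacyl CH, O7, C8) is disconnected at the ring-fusion bond C1–C5. A samarium diiodide ketyl–olefin cyclization makes it: the ketone carbon C1 of an acyclic (R)-α-cinnamyloxy-α'-hydroxy ketone, turned into a nucleophilic ketyl radical, adds 5-exo to the styrene carbon C5. The step exploits the tertiary carbinol at C1 next to C5 and the radical-stabilising guaiacyl group on C6; it closes ring A (C1–C2–O3–C4–C5) and sets C1 and C5 from C2 alone. Ring B (C5–C6–O7–C8–C1) then follows by quinone methide etherification.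

Key step: step 9

Remark on names: ArS stands for 4-(tert-butyldimethylsilyloxy)-3,5-dimethoxyphenyl; core locants are those given in the strategy paragraph.

Assumption: the (S,S)-configured transfer-hydrogenation catalyst is expected to give the (R)-hydroxy ester, by analogy with aryl ketones; if the sense were opposite, the (R,R)-catalyst would be used.

**Step 1**
Reactants: 1 4-bromo-2,6-dimethoxyphenol
Product: 2 tert-butyl(4-bromo-2,6-dimethoxyphenoxy)dimethylsilane
Conditions: TBSCl, imidazole, DMF, rt
Reagents that add atoms: tert-butyldimethylsilyl chloride, CC(C)(C)[Si](C)(C)Cl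
Why: Imidazole-promoted O-silylation of the hindered phenol masks the acidic OH for the lithiation, and the silyl ether is kept until the last step.

**Step 2**
Reactants: 2 tert-butyl(4-bromo-2,6-dimethoxyphenoxy)dimethylsilane; 3 diethyl oxalate
Product: 5 ethyl 2-[4-(tert-butyldimethylsilyloxy)-3,5-dimethoxyphenyl]-2-oxoacetate, via aryllithium 4 (not isolated)
Conditions: n-BuLi, THF, −78 °C; then transfer into 3 (3 equiv), THF, −78 °C; NH4Cl aq.
Reagents that add atoms: none
Why: Bromine–lithium exchange gives aryllithium 4, and its inverse addition to excess oxalate diester at −78 °C should stop at the α-keto ester (acylation of an organolithium).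

**Step 3**
Reactants: 5 ethyl 2-[ArS]-2-oxoacetate
Product: 6 ethyl (2R)-2-[ArS]-2-hydroxyacetate
Conditions: RuCl[(S,S)-TsDPEN](p-cymene) (1 mol%), HCO2H/Et3N (5:2), DMF, rt
Reagents that add atoms: none
Why: Noyori asymmetric transfer hydrogenation of an aryl α-keto ester, in which the aryl/arene CH–π contact of the six-membered hydride-transfer transition state fixes the carbonyl face and is expected to set the (R)-carbinol, the only stereocentre carried on to C2 of the target.

**Step 4**
Reactants: 6 ethyl (2R)-2-[ArS]-2-hydroxyacetate; 7 allyl bromide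
Product: 8 ethyl (2R)-2-(allyloxy)-2-[ArS]acetate
Conditions: Ag2O, 4 Å molecular sieves, Et2O, rt, dark
Reagents that add atoms: none
Why: Silver oxide-mediated Williamson O-allylation is essentially non-basic, so the benzylic α-ester centre should not enolise and should stay (R).

**Step 5**
Reactants: 8 ethyl (2R)-2-(allyloxy)-2-[ArS]acetate
Product: 9 (2R)-2-(allyloxy)-2-[ArS]-N-methoxy-N-methylacetamide
Conditions: MeNH(OMe)·HCl, AlMe3, CH2Cl2, 0 °C to rt
Reagents that add atoms: N,O-dimethylhydroxylamine hydrochloride, CNOC.Cl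
Why: Weinreb aminolysis of the ester by the aluminium amide made in the flask is Lewis acidic and non-enolising, so the stereocentre should be retained.

**Step 6**
Reactants: 9 (2R)-2-(allyloxy)-2-[ArS]-N-methoxy-N-methylacetamide; 10 tributyl[(methoxymethoxy)methyl]stannane
Product: 12 (1R)-1-(allyloxy)-1-[ArS]-3-(methoxymethoxy)propan-2-one, via alkoxymethyllithium 11 (not isolated)
Conditions: 10, n-BuLi, THF, −78 °C; then 9, THF, −78 °C; NH4Cl aq. at −78 °C
Reagents that add atoms: none
Why: Tin–lithium exchange gives the hydroxymethyl anion equivalent 11, which should add once to the Weinreb amide through the chelated tetrahedral intermediate, addition at −78 °C being expected to outrun α-deprotonation.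

**Step 7**
Reactants: 12 (1R)-1-(allyloxy)-1-[ArS]-3-(methoxymethoxy)propan-2-one
Product: 13 (1R)-1-(allyloxy)-1-[ArS]-3-hydroxypropan-2-one
Conditions: Me2BBr, CH2Cl2, −78 °C; then NaHCO3 aq.
Reagents that add atoms: none
Why: Bromodimethylborane cleaves the methoxymethyl acetal at −78 °C (Lewis acid acetal cleavage), which should spare the aryl silyl ether, the allyl ether and the enolisable benzylic centre.

**Step 8**
Reactants: 13 (1R)-1-(allyloxy)-1-[ArS]-3-hydroxypropan-2-one; 14 2-methoxy-4-vinylphenol
Product: 15 (1R)-1-[ArS]-3-hydroxy-1-{[(2E)-3-(4-hydroxy-3-methoxyphenyl)prop-2-en-1-yl]oxy}propan-2-one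
Conditions: second-generation Grubbs catalyst RuCl2(=CHPh)(PCy3)(H2IMes) (5 mol%), 14 (3 equiv), CH2Cl2, 40 °C
Reagents that add atoms: none
Why: Olefin cross-metathesis of the terminal allyl ether with the styrene is thermodynamically (E)-selective and tolerant of ketone, alcohol and phenol, and it installs the radical acceptor and the guaiacyl ring in one step.

**Step 9**
Reactants: 15 (1R)-1-[ArS]-3-hydroxy-1-{[(2E)-3-(4-hydroxy-3-methoxyphenyl)prop-2-en-1-yl]oxy}propan-2-one
Product: 16 (2R,3S,4S)-2-[ArS]-4-(4-hydroxy-3-methoxybenzyl)-3-(hydroxymethyl)oxolan-3-ol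
Conditions: SmI2 (3 equiv, slow addition), HMPA (12 equiv), t-BuOH (2 equiv), THF, −78 to 0 °C
Reagents that add atoms: none
Why: SmI2 activated by HMPA transfers one electron to the ketone of 15 to give a samarium ketyl centred on C1, which adds to the styrene carbon C5; the guaiacyl-stabilised benzylic radical at C6 is then reduced by a second SmI2 and protonated by t-BuOH. The closest known reaction type is the samarium diiodide ketyl–olefin reductive cyclization onto a styrene-type acceptor. Ring A (C1–C2–O3–C4–C5) closes in the 5-exo-trig mode. Both new stereocentres are controlled by the existing C2 centre in a chair-like transition state: the C2 aryl group sits pseudo-equatorial and should end trans to the new benzyl arm on C5, and the bulky solvated O–Sm group turns away from the alkene, so that OH is trans and CH2OH cis to that arm, the (3S,4S) arrangement that ring B needs for cis fusion. The step needs cyclization to outrun β-elimination of the α-oxygen substituents and plain carbonyl reduction, and 5-exo attack to beat 6-endo attack; the fast addition of a ketyl to a styrene (benzylic radical), the poor leaving ability of alkoxide and slow addition of the reductant at low temperature should secure this.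

**Step 10**
Reactants: 16 (2R,3S,4S)-2-[ArS]-4-(4-hydroxy-3-methoxybenzyl)-3-(hydroxymethyl)oxolan-3-ol
Product: 18 (1S,2R,5R,6S)-2-[ArS]-6-(4-hydroxy-3-methoxyphenyl)-3,7-dioxabicyclo[3.3.0]octan-1-ol, via quinone methide 17 (not isolated)
Conditions: DDQ (1.0 equiv), CH2Cl2, −20 to 0 °C
Reagents that add atoms: none
Why: DDQ dehydrogenates the free 4-alkyl-2-methoxyphenol to p-quinone methide 17 (the silylated syringyl ring cannot react this way) and the primary hydroxyl adds 1,6 in a 5-exo closure of ring B (oxidative quinone methide etherification); cis fusion is enforced by the bicycle and the aryl group is expected to take the exo position at C6, trans to C4, as in the quinone methide closures that lead to pinoresinol-type lignans.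

**Step 11**
Reactants: 18 (1S,2R,5R,6S)-2-[ArS]-6-(4-hydroxy-3-methoxyphenyl)-3,7-dioxabicyclo[3.3.0]octan-1-ol
Product: 19 fraxiresinol
Conditions: TBAF, AcOH, THF, 0 °C
Reagents that add atoms: none
Why: Fluoride cleaves the aryl silyl ether, acetic acid buffers the medium to protect the base- and air-sensitive bis-phenol, and no stereocentre is touched.

**Compound list**

1 | 4-bromo-2,6-dimethoxyphenol | COc1cc(Br)cc(OC)c1O | starting material
2 | tert-butyl(4-bromo-2,6-dimethoxyphenoxy)dimethylsilane | COc1cc(Br)cc(OC)c1O[Si](C)(C)C(C)(C)C | intermediate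
3 | diethyl oxalate | CCOC(=O)C(=O)OCC | starting material
4 | [4-(tert-butyldimethylsilyloxy)-3,5-dimethoxyphenyl]lithium | [Li]c1cc(OC)c(O[Si](C)(C)C(C)(C)C)c(OC)c1 | intermediate
5 | ethyl 2-[4-(tert-butyldimethylsilyloxy)-3,5-dimethoxyphenyl]-2-oxoacetate | CCOC(=O)C(=O)c1cc(OC)c(O[Si](C)(C)C(C)(C)C)c(OC)c1 | intermediate
6 | ethyl (2R)-2-[4-(tert-butyldimethylsilyloxy)-3,5-dimethoxyphenyl]-2-hydroxyacetate | CCOC(=O)[C@H](O)c1cc(OC)c(O[Si](C)(C)C(C)(C)C)c(OC)c1 | intermediate
7 | allyl bromide | C=CCBr | starting material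
8 | ethyl (2R)-2-(allyloxy)-2-[4-(tert-butyldimethylsilyloxy)-3,5-dimethoxyphenyl]acetate | CCOC(=O)[C@H](OCC=C)c1cc(OC)c(O[Si](C)(C)C(C)(C)C)c(OC)c1 | intermediate
9 | (2R)-2-(allyloxy)-2-[4-(tert-butyldimethylsilyloxy)-3,5-dimethoxyphenyl]-N-methoxy-N-methylacetamide | CON(C)C(=O)[C@H](OCC=C)c1cc(OC)c(O[Si](C)(C)C(C)(C)C)c(OC)c1 | intermediate
10 | tributyl[(methoxymethoxy)methyl]stannane | CCCC[Sn](CCCC)(CCCC)COCOC | starting material
11 | [(methoxymethoxy)methyl]lithium | [Li]COCOC | intermediate
12 | (1R)-1-(allyloxy)-1-[4-(tert-butyldimethylsilyloxy)-3,5-dimethoxyphenyl]-3-(methoxymethoxy)propan-2-one | COCOCC(=O)[C@H](OCC=C)c1cc(OC)c(O[Si](C)(C)C(C)(C)C)c(OC)c1 | intermediate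
13 | (1R)-1-(allyloxy)-1-[4-(tert-butyldimethylsilyloxy)-3,5-dimethoxyphenyl]-3-hydroxypropan-2-one | OCC(=O)[C@H](OCC=C)c1cc(OC)c(O[Si](C)(C)C(C)(C)C)c(OC)c1 | intermediate
14 | 2-methoxy-4-vinylphenol | C=Cc1ccc(O)c(OC)c1 | starting material
15 | (1R)-1-[4-(tert-butyldimethylsilyloxy)-3,5-dimethoxyphenyl]-3-hydroxy-1-{[(2E)-3-(4-hydroxy-3-methoxyphenyl)prop-2-en-1-yl]oxy}propan-2-one | OCC(=O)[C@H](OC/C=C/c1ccc(O)c(OC)c1)c1cc(OC)c(O[Si](C)(C)C(C)(C)C)c(OC)c1 | intermediate
16 | (2R,3S,4S)-2-[4-(tert-butyldimethylsilyloxy)-3,5-dimethoxyphenyl]-4-(4-hydroxy-3-methoxybenzyl)-3-(hydroxymethyl)oxolan-3-ol | OC[C@]1(O)[C@@H](c2cc(OC)c(O[Si](C)(C)C(C)(C)C)c(OC)c2)OC[C@@H]1Cc1ccc(O)c(OC)c1 | intermediate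
17 | 4-{[(3S,4S,5R)-5-[4-(tert-butyldimethylsilyloxy)-3,5-dimethoxyphenyl]-4-hydroxy-4-(hydroxymethyl)oxolan-3-yl]methylidene}-2-methoxycyclohexa-2,5-dien-1-one | OC[C@]1(O)[C@@H](c2cc(OC)c(O[Si](C)(C)C(C)(C)C)c(OC)c2)OC[C@@H]1C=C1C=CC(=O)C(OC)=C1 | intermediate
18 | (1S,2R,5R,6S)-2-[4-(tert-butyldimethylsilyloxy)-3,5-dimethoxyphenyl]-6-(4-hydroxy-3-methoxyphenyl)-3,7-dioxabicyclo[3.3.0]octan-1-ol | COc1cc([C@H]2OC[C@]3(O)[C@@H](c4cc(OC)c(O[Si](C)(C)C(C)(C)C)c(OC)c4)OC[C@H]23)ccc1O | intermediate
19 | fraxiresinol, (1S,2R,5R,6S)-2-(4-hydroxy-3,5-dimethoxyphenyl)-6-(4-hydroxy-3-methoxyphenyl)-3,7-dioxabicyclo[3.3.0]octan-1-ol | COc1cc([C@H]2OC[C@]3(O)[C@@H](c4cc(OC)c(O)c(OC)c4)OC[C@H]23)ccc1O | target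

**Step count.** Total: 11 steps. Longest linear sequence: 11 steps (1 to 19); compounds 3, 7, 10 and 14 enter as purchased building blocks.

**Steps most likely to fail**

Step 9. The samarium ketyl may lose one of its α-oxygen substituents (β-elimination of the cinnamyl alkoxide or of the hydroxyl) or be reduced to the open-chain alcohol before it cyclizes, and facial selectivity at C1 may be incomplete. The fallback closes the same bond by a polar route and sets out from 15. Treatment with Me2AlCl (3 equiv) in CH2Cl2 at −78 to −40 °C should chelate and activate the ketone, the electron-rich styrene carbon C5 should attack C1 (Prins-type carbonyl–alkene addition), and the benzylic cation at C6 should be captured by the primary aluminium alkoxide. This would close both rings at once and give 18 directly, so the fallback rejoins the route at 18 and step 10 is not needed. It makes no new compound.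

Step 10. The product is itself a p-hydroxybenzyl ether, so remaining oxidant may over-oxidise it, and reversible quinone methide formation may erode the exo selectivity at C6. The fallback avoids any free phenol during the oxidation and sets out from 16. Phenoxide-selective silylation (TBSCl, Et3N, CH2Cl2, 0 °C) should give (2R,3S,4S)-2-[ArS]-4-[4-(tert-butyldimethylsilyloxy)-3-methoxybenzyl]-3-(hydroxymethyl)oxolan-3-ol F1. DDQ in CH2Cl2 at rt should then abstract hydride from the electron-rich silyloxybenzylic CH2, and capture of the cation by the primary hydroxyl should give fraxiresinol bis(tert-butyldimethylsilyl) ether F2. TBAF/AcOH in THF removes both silyl groups, and the fallback rejoins the route at 19.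

Step 6. The basic organolithium may deprotonate the benzylic α-position of the Weinreb amide (loss of enantiopurity), and the later acetal cleavage of step 7 adds a second hazard. The fallback introduces the hydroxymethyl carbon under non-basic conditions and sets out from 8. Neutral ester hydrolysis (Me3SnOH, 1,2-dichloroethane, 80 °C) should give (2R)-2-(allyloxy)-2-[ArS]acetic acid F3. Isobutyl chloroformate and N-methylmorpholine in THF at −15 °C give the mixed isobutyl carbonic anhydride F4, which is not isolated. Diazomethane in Et2O at 0 °C then gives (3R)-3-(allyloxy)-3-[ArS]-1-diazopropan-2-one F5 (diazoketone formation as in the Arndt–Eistert sequence). Acid-mediated hydrolysis of the diazoketone (dilute H2SO4, 1,4-dioxane/water, 40 °C) should give hydroxy ketone 13, where the fallback rejoins the route; steps 5 to 7 are bypassed.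

**Further compounds**

F0 | step 9 | none | none
F1 | step 10 | (2R,3S,4S)-2-[4-(tert-butyldimethylsilyloxy)-3,5-dimethoxyphenyl]-4-[4-(tert-butyldimethylsilyloxy)-3-methoxybenzyl]-3-(hydroxymethyl)oxolan-3-ol | OC[C@]1(O)[C@@H](c2cc(OC)c(O[Si](C)(C)C(C)(C)C)c(OC)c2)OC[C@@H]1Cc1ccc(O[Si](C)(C)C(C)(C)C)c(OC)c1
F2 | step 10 | fraxiresinol bis(tert-butyldimethylsilyl) ether | COc1cc([C@H]2OC[C@]3(O)[C@@H](c4cc(OC)c(O[Si](C)(C)C(C)(C)C)c(OC)c4)OC[C@H]23)ccc1O[Si](C)(C)C(C)(C)C
F3 | step 6 | (2R)-2-(allyloxy)-2-[4-(tert-butyldimethylsilyloxy)-3,5-dimethoxyphenyl]acetic acid | OC(=O)[C@H](OCC=C)c1cc(OC)c(O[Si](C)(C)C(C)(C)C)c(OC)c1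
F4 | step 6 | (2R)-2-(allyloxy)-2-[4-(tert-butyldimethylsilyloxy)-3,5-dimethoxyphenyl]acetic isobutyl carbonic anhydride | CC(C)COC(=O)OC(=O)[C@H](OCC=C)c1cc(OC)c(O[Si](C)(C)C(C)(C)C)c(OC)c1
F5 | step 6 | (3R)-3-(allyloxy)-3-[4-(tert-butyldimethylsilyloxy)-3,5-dimethoxyphenyl]-1-diazopropan-2-one | [N-]=[N+]=CC(=O)[C@H](OCC=C)c1cc(OC)c(O[Si](C)(C)C(C)(C)C)c(OC)c1
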